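The plan rests on cutting the single bond between the benzene-ring carbon para to the phenolic oxygen and the benzylic CH2 of the O–CH2–CH2 tether. Both of these carbons can be bought or made as C–Br electrophiles. One nickel/photoredox cross-electrophile coupling therefore joins the complete C36 ester side chain to the protected phenol ring in a single operation. No organometallic reagent is needed that would attack the ester or eliminate the β-acyloxy group. The precursor pair is the 2-bromoethyl ester of hexatriacontanoic acid, made in one esterification, and commercial O-silylated 4-bromophenol. A buffered fluoride desilylation then releases the target. No ring and no stereocentre has to be built.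

Key step: step 2

Assumption: the acyl chain is read as 36 carbons counting the carbonyl carbon (hexatriacontanoyl; target C44H80O3, achiral), and acid 1 is taken as a catalogue item of speciality lipid suppliers.

Design note: the costly waxy bromo ester is made the limiting partner of the coupling and the cheap aryl bromide is used in excess. An inert aromatic co-solvent, dilution and mild warming keep the wax in solution under irradiation.

Step 1
Reactants: 1 hexatriacontanoic acid; 2 2-bromoethanol
Product: 3 2-bromoethyl hexatriacontanoate
Conditions: 2 (5 equiv), p-TsOH·H2O (10 mol %), toluene, reflux, Dean–Stark; aqueous wash, recrystallisation from acetone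
Reagents that add atoms: none
Why: Fischer esterification driven forward by excess alcohol and azeotropic water removal; boiling toluene dissolves the C36 acid, no chloride is present that could exchange with the primary bromide, and the C–Br bond is inert to catalytic sulfonic acid.

Step 2
Reactants: 3 2-bromoethyl hexatriacontanoate; 4 tert-butyl(4-bromophenoxy)dimethylsilane
Product: 5 2-[4-(tert-butyldimethylsilyloxy)phenyl]ethyl hexatriacontanoate
Conditions: 4 (2 equiv), NiCl2(dimethoxyethane) (5 mol %), dtbbpy (5 mol %), [Ir(dF(CF3)ppy)2(dtbbpy)]PF6 (1 mol %), (Me3Si)3SiH (1.2 equiv), Na2CO3 (2 equiv), DME/PhCF3 1:1 (0.03 M in 3), degassed, blue LEDs (450 nm), 45 °C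
Reagents that add atoms: none
Why: Zerovalent nickel bearing dtbbpy inserts into the aryl C–Br bond of 4 to give a divalent aryl nickel bromide, while the photoexcited iridium complex oxidises bromide to a bromine atom that removes the Si–H hydrogen of (Me3Si)3SiH. The silyl radical abstracts bromine from 3, the 2-(acyloxy)ethyl radical is captured by the aryl nickel species, reductive elimination from trivalent nickel forms the aryl–CH2 bond, and the reduced photocatalyst returns monovalent nickel to the zerovalent state. The closest known reaction type is exactly this silyl-radical-mediated nickel/photoredox cross-electrophile coupling of aryl bromides with primary alkyl bromides, which tolerates esters and silyl ethers. No ring is closed and no stereocentre is formed. The step needs cross- over homo-coupling, secured because the sp2 C–Br bond responds only to nickel insertion and the sp3 C–Br bond only to halogen-atom abstraction by silicon, and helped by using cheap 4 in excess so that the radical from costly 3 always meets an aryl nickel trap. Carboxylate is a poor leaving group from a β-radical, its 1,2-shift across the CH2–CH2 unit is degenerate, reductive elimination should outpace β-acyloxy loss at nickel, and the silyl ether keeps the acidic phenol from C–O coupling or protonolysis.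

Step 3
Reactants: 5 2-[4-(tert-butyldimethylsilyloxy)phenyl]ethyl hexatriacontanoate
Product: 6 2-(4-hydroxyphenyl)ethyl hexatriacontanoate (target CNP0275784.0)
Conditions: Bu4NF (1.2 equiv), AcOH (1.5 equiv), THF, 35 °C
Reagents that add atoms: none
Why: Buffered fluoride desilylation of an aryl silyl ether, in which fluoride attacks silicon and expels the phenoxide, and acetic acid protonates it at once so the medium never becomes basic enough to hydrolyse or transesterify the alkyl ester.

Compound list
1 | hexatriacontanoic acid | CCCCCCCCCCCCCCCCCCCCCCCCCCCCCCCCCCCC(=O)O | starting material
2 | 2-bromoethanol | OCCBr | starting material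
3 | 2-bromoethyl hexatriacontanoate | CCCCCCCCCCCCCCCCCCCCCCCCCCCCCCCCCCCC(=O)OCCBr | intermediate
4 | tert-butyl(4-bromophenoxy)dimethylsilane | CC(C)(C)[Si](C)(C)Oc1ccc(Br)cc1 | starting material
5 | 2-[4-(tert-butyldimethylsilyloxy)phenyl]ethyl hexatriacontanoate | CCCCCCCCCCCCCCCCCCCCCCCCCCCCCCCCCCCC(=O)OCCc1ccc(O[Si](C)(C)C(C)(C)C)cc1 | intermediate
6 | 2-(4-hydroxyphenyl)ethyl hexatriacontanoate | CCCCCCCCCCCCCCCCCCCCCCCCCCCCCCCCCCCC(=O)OCCc1ccc(O)cc1 | target

Total step count: 3
Longest linear sequence: 3 steps (1 → 3 → 5 → 6)

Steps most likely to fail

**Step 2.**
- What may go wrong:
  - hydrogen-atom transfer from the silane to the 2-(acyloxy)ethyl radical before nickel captures it, which simply reduces the C–Br bond;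
  - slow oxidative addition into the electron-rich aryl bromide;
  - loss of carboxylate from an alkyl nickel intermediate;
  - crystallisation of the waxy ester out of the irradiated medium.
- Fallback: the same aryl–CH2 bond is made by polar chemistry, setting out from 4. Magnesium insertion (Mg turnings, THF) should give [4-(tert-butyldimethylsilyloxy)phenyl]magnesium bromide F1. This opens ethylene oxide (THF solution, CuI 10 mol %, −20 to 0 °C) to give 2-[4-(tert-butyldimethylsilyloxy)phenyl]ethanol F2. Steglich esterification of F2 with acid 1 (EDC·HCl, DMAP, CH2Cl2/toluene, 40 °C) comes back to the route at 5.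

**Step 3.**
- What may go wrong:
  - incomplete desilylation because the substrate dissolves poorly;
  - acyl transfer and ester cleavage if the buffer is exhausted and phenoxide or basic fluoride builds up.
- Fallback: a protecting group that leaves under neutral, non-nucleophilic conditions, setting out from 3. Compound 3 is coupled under the step 2 conditions with commercial 1-(benzyloxy)-4-bromobenzene to give 2-[4-(benzyloxy)phenyl]ethyl hexatriacontanoate F3. Hydrogenolysis (H2 1 atm, Pd/C, THF/EtOAc, 40 °C) cleaves the benzyl ether while the homobenzylic ester stays intact, and the sequence comes back at 6.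

**Step 1.**
- What may go wrong:
  - stalling of the equilibrium short of full conversion;
  - acid-promoted self-condensation of the bromo alcohol at reflux.
- Fallback: irreversible acylation in place of equilibrium esterification, setting out from 1. Oxalyl chloride (cat. DMF, toluene, 50 °C) should give hexatriacontanoyl chloride F4. After evaporation, F4 is heated with 2 (1.5 equiv) in toluene at 70 °C under a nitrogen sweep without amine base, and the sequence comes back at 3.

Further compounds
F1 | step 2 | [4-(tert-butyldimethylsilyloxy)phenyl]magnesium bromide | CC(C)(C)[Si](C)(C)Oc1ccc([Mg]Br)cc1
F2 | step 2 | 2-[4-(tert-butyldimethylsilyloxy)phenyl]ethanol | CC(C)(C)[Si](C)(C)Oc1ccc(CCO)cc1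
F3 | step 3 | 2-[4-(benzyloxy)phenyl]ethyl hexatriacontanoate | CCCCCCCCCCCCCCCCCCCCCCCCCCCCCCCCCCCC(=O)OCCc1ccc(OCc2ccccc2)cc1
F4 | step 1 | hexatriacontanoyl chloride | CCCCCCCCCCCCCCCCCCCCCCCCCCCCCCCCCCCC(=O)Cl
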